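**Plan**

Numbering of the 3,7-dioxabicyclo[3.3.0]octane core: C1 and C5 are the bridgeheads, C2 carries the hydroxyaryl group (ring A: C1–C2–O3–C4–C5), C6 carries the prenyloxyaryl group (ring B: C5–C6–O7–C8–C1).
Retrosynthesis: ring B is raised at C8 to a γ-lactone and C1 is given a CO2Me group; ring A is then cut at C1–C2 and O3–C4 in one carbonyl (3+2) disconnection, giving O-tosylvanillin and a lactone-fused cyclopropane made of C1, C5 and C4.
Enabling feature: C4 is a bare CH2 between O3 and bridgehead C5, and bridgehead C1 lies α to C8. With C8 as a carbonyl and an ester on C1, the C1–C4 cyclopropane bond is a masked C1-enolate/C4-electrophile pair that iodide unlocks.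
Forward order: aryl allylic alcohol → diazomalonate → intramolecular cyclopropanation (lactone ring B plus cyclopropane) → iodide-relayed (3+2) with the aldehyde (ring A) → loss of CO2Me → lactone reduced and re-closed as the ether → phenol released.
Stereochemistry: C6 comes from a Sharpless kinetic resolution; C6 directs C5 and C1 in the cyclopropanation (aryl exo); the cis ring fusion is enforced by strain; C2 is set in the key step (aryl exo).

Key step: step 8

Remark: the target is the mono-prenyl ether in the enantiomeric series of (+)-pinoresinol, (1S,2R,5S,6R), with both aryl groups exo; aldehyde 13 is prepared in step 7 and not assumed to be purchasable.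

**Route**

Step 1
Reactants: 1 vanillin, 2 prenyl bromide
Product: 3 3-methoxy-4-(3-methylbut-2-enyloxy)benzaldehyde
Conditions: K2CO3, DMF, 25 °C
Reagents that add atoms: prenyl bromide 2, CC(C)=CCBr
Why: Williamson ether synthesis, in which the phenoxide displaces the primary allylic bromide (SN2) and no stereocenter is formed.

Step 2
Reactants: 3 3-methoxy-4-(3-methylbut-2-enyloxy)benzaldehyde, 4 vinylmagnesium bromide
Product: 5 rac-1-[3-methoxy-4-(3-methylbut-2-enyloxy)phenyl]prop-2-en-1-ol
Conditions: THF, −78 → 0 °C; aq. NH4Cl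
Reagents that add atoms: vinylmagnesium bromide 4, C=C[Mg]Br
Why: Grignard 1,2-addition to the non-enolisable aryl aldehyde gives the secondary allylic alcohol as a racemate, which is resolved in step 3.

Step 3
Reactants: 5 rac-1-[3-methoxy-4-(3-methylbut-2-enyloxy)phenyl]prop-2-en-1-ol
Product: 6 (R)-1-[3-methoxy-4-(3-methylbut-2-enyloxy)phenyl]prop-2-en-1-ol
Conditions: Ti(OiPr)4, D-(−)-diisopropyl tartrate, t-BuOOH (0.6 equiv), 4 Å MS, CH2Cl2, −20 °C, run to just past half conversion
Reagents that add atoms: none
Why: Sharpless kinetic resolution, in which the tetravalent titanium–D-tartrate–peroxide complex epoxidises the (S)-carbinol much faster (to the erythro epoxy alcohol), so the (R)-alcohol should be recovered in high enantiomeric purity, while the prenyl alkene has no allylic hydroxyl and should not be epoxidised.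

Step 4
Reactants: 6 (R)-1-[3-methoxy-4-(3-methylbut-2-enyloxy)phenyl]prop-2-en-1-ol, 7 methyl malonyl chloride
Product: 8 methyl (R)-1-[3-methoxy-4-(3-methylbut-2-enyloxy)phenyl]prop-2-enyl propanedioate
Conditions: pyridine, CH2Cl2, 0 °C
Reagents that add atoms: methyl malonyl chloride 7, COC(=O)CC(=O)Cl
Why: Acylation of the alcohol by the acid chloride (nucleophilic acyl substitution) does not touch the C–O bond, so the (R) configuration is retained.

Step 5
Reactants: 8 methyl (R)-1-[3-methoxy-4-(3-methylbut-2-enyloxy)phenyl]prop-2-enyl propanedioate, 9 4-acetamidobenzenesulfonyl azide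
Product: 10 methyl (R)-1-[3-methoxy-4-(3-methylbut-2-enyloxy)phenyl]prop-2-enyl 2-diazopropanedioate
Conditions: Et3N, MeCN, 0 → 25 °C
Reagents that add atoms: 4-acetamidobenzenesulfonyl azide 9, CC(=O)Nc1ccc(cc1)S(=O)(=O)N=[N+]=[N-]
Why: Regitz diazo transfer from the sulfonyl azide to the amine-generated malonate enolate gives the diazomalonate without affecting the stereocenter.

Step 6
Reactants: 10 methyl (R)-1-[3-methoxy-4-(3-methylbut-2-enyloxy)phenyl]prop-2-enyl 2-diazopropanedioate
Product: 11 methyl (1S,4R,5R)-4-[3-methoxy-4-(3-methylbut-2-enyloxy)phenyl]-2-oxo-3-oxabicyclo[3.1.0]hexane-1-carboxylate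
Conditions: Rh2(OAc)4 (2 mol %), benzene, 80 °C, slow addition of 10
Reagents that add atoms: none
Why: Rhodium-carbenoid intramolecular cyclopropanation of the tethered terminal alkene closes the γ-lactone and the three-membered ring at once, and the carbinol stereocenter should direct the addition so that the aryl group lies anti to the new cyclopropane (carbinol hydrogen eclipsing the alkene in the transition state), which sets C1 and C5 of the bicycle.

Step 7
Reactants: 1 vanillin, 12 4-toluenesulfonyl chloride
Product: 13 4-formyl-2-methoxyphenyl 4-methylbenzenesulfonate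
Conditions: Et3N, DMAP (cat.), CH2Cl2, 0 → 25 °C
Reagents that add atoms: 4-toluenesulfonyl chloride 12, Cc1ccc(cc1)S(=O)(=O)Cl
Why: Sulfonylation of the phenol gives an aryl sulfonate that is stable to Lewis acid, hydride and mild base and that also raises the electrophilicity of the aldehyde.

Step 8
Reactants: 11 methyl (1S,4R,5R)-4-[3-methoxy-4-(3-methylbut-2-enyloxy)phenyl]-2-oxo-3-oxabicyclo[3.1.0]hexane-1-carboxylate, 13 4-formyl-2-methoxyphenyl 4-methylbenzenesulfonate
Product: 16 methyl (1R,2S,5S,6R)-2-[3-methoxy-4-(tosyloxy)phenyl]-6-[3-methoxy-4-(3-methylbut-2-enyloxy)phenyl]-8-oxo-3,7-dioxabicyclo[3.3.0]octane-1-carboxylate, via γ-iodo magnesium enolate 14 (not isolated), via γ-iodo magnesium aldolate 15 (not isolated)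
Conditions: MgI2 (0.5 equiv), 4 Å MS, THF, 65 °C
Reagents that add atoms: none
Why: Proposed new method: MgI2 chelates the lactone and ester carbonyls of 11, iodide opens the cyclopropane by SN2 attack at its unhindered CH2 carbon (the exocyclic cyclopropane bond overlaps with both carbonyl π systems), the magnesium enolate 14 adds to aldehyde 13, and the oxygen of aldolate 15 displaces iodide, so that the C1–C2 and O3–C4 bonds of the bicycle form in one flask. The closest known reaction types are the MgI2-mediated ring expansion of acceptor-activated cyclopropanes with imines or nitrones and the annulation of γ-halocarbanions with aldehydes to tetrahydrofurans, whereas the sequence with an aldehyde on a lactone-fused cyclopropane carboxylate is not established. Ring A closes in a 5-exo-tet mode (intramolecular Williamson displacement of the primary iodide), which only the aldolate with the new C–C bond cis to CH2I can reach, so bridgehead C1 is fixed by the untouched C5 and the ring fusion must be cis. The aldol is reversible, so aldolates that cannot close revert to 14, and of the two C2 epimers the one that closes with the aryl group on the convex face, away from the lactone ring, should be the faster, which sets C2 with the aryl group exo. The step needs iodide attack at CH2 and not at the ring-fusion carbon or the benzylic lactone carbon, which the primary nature of that carbon should secure, and it needs a reactive non-enolisable aldehyde, which the sulfonate-bearing 13 provides.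

Step 9
Reactants: 16 methyl (1R,2S,5S,6R)-2-[3-methoxy-4-(tosyloxy)phenyl]-6-[3-methoxy-4-(3-methylbut-2-enyloxy)phenyl]-8-oxo-3,7-dioxabicyclo[3.3.0]octane-1-carboxylate
Product: 18 (1R,2R,5S,6R)-2-[3-methoxy-4-(tosyloxy)phenyl]-6-[3-methoxy-4-(3-methylbut-2-enyloxy)phenyl]-3,7-dioxabicyclo[3.3.0]octan-8-one, via lithium carboxylate 17 (not isolated)
Conditions: LiCl, H2O (2 equiv), DMSO, 130 °C
Reagents that add atoms: none
Why: Krapcho dealkoxycarbonylation, in which chloride demethylates the ester (SN2), carboxylate 17 loses CO2 to the lactone enolate, and protonation can only give the cis-fused bicycle, which places the new bridgehead hydrogen on the convex face.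

Step 10
Reactants: 18 (1R,2R,5S,6R)-2-[3-methoxy-4-(tosyloxy)phenyl]-6-[3-methoxy-4-(3-methylbut-2-enyloxy)phenyl]-3,7-dioxabicyclo[3.3.0]octan-8-one
Product: 19 4-{(2R,3S,4S)-4-[(R)-hydroxy[3-methoxy-4-(3-methylbut-2-enyloxy)phenyl]methyl]-3-(hydroxymethyl)oxolan-2-yl}-2-methoxyphenyl 4-methylbenzenesulfonate
Conditions: LiBH4, THF, 0 → 40 °C; aq. NH4Cl
Reagents that add atoms: none
Why: Hydride reduction of the γ-lactone by LiBH4 gives the 1,4-diol without changing any stereocenter and should leave the aryl sulfonate, the aryl ethers and the trisubstituted alkene untouched.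

Step 11
Reactants: 19 4-{(2R,3S,4S)-4-[(R)-hydroxy[3-methoxy-4-(3-methylbut-2-enyloxy)phenyl]methyl]-3-(hydroxymethyl)oxolan-2-yl}-2-methoxyphenyl 4-methylbenzenesulfonate
Product: 21 4-{(1S,2R,5S,6R)-6-[3-methoxy-4-(3-methylbut-2-enyloxy)phenyl]-3,7-dioxabicyclo[3.3.0]octan-2-yl}-2-methoxyphenyl 4-methylbenzenesulfonate, via primary mesylate 20 (not isolated)
Conditions: MsCl (1.1 equiv), Et3N, CH2Cl2, −20 → 25 °C
Reagents that add atoms: none
Why: Selective mesylation of the primary alcohol followed by intramolecular Williamson displacement (5-exo-tet) by the secondary benzylic hydroxyl closes ring B with retention at the benzylic carbon C6.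

Step 12
Reactants: 21 4-{(1S,2R,5S,6R)-6-[3-methoxy-4-(3-methylbut-2-enyloxy)phenyl]-3,7-dioxabicyclo[3.3.0]octan-2-yl}-2-methoxyphenyl 4-methylbenzenesulfonate
Product: 22 4-{(1S,2R,5S,6R)-6-[3-methoxy-4-(3-methylbut-2-enyloxy)phenyl]-3,7-dioxabicyclo[3.3.0]octan-2-yl}-2-methoxyphenol (target)
Conditions: KOH, MeOH/THF/H2O, 60 °C; then dilute HCl to pH 7 at 0 °C
Reagents that add atoms: none
Why: Hydrolysis of the aryl sulfonate by hydroxide attack at sulfur (S–O cleavage) releases the phenoxide, while the ethers, the prenyl group and the four stereocenters are inert to base.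

**Compound list**

1 | vanillin (4-hydroxy-3-methoxybenzaldehyde) | COc1cc(C=O)ccc1O | starting material
2 | prenyl bromide (1-bromo-3-methylbut-2-ene) | CC(C)=CCBr | starting material
3 | 3-methoxy-4-(3-methylbut-2-enyloxy)benzaldehyde | COc1cc(C=O)ccc1OCC=C(C)C | intermediate
4 | vinylmagnesium bromide | C=C[Mg]Br | starting material
5 | rac-1-[3-methoxy-4-(3-methylbut-2-enyloxy)phenyl]prop-2-en-1-ol | C=CC(O)c1ccc(OCC=C(C)C)c(OC)c1 | intermediate
6 | (R)-1-[3-methoxy-4-(3-methylbut-2-enyloxy)phenyl]prop-2-en-1-ol | C=C[C@@H](O)c1ccc(OCC=C(C)C)c(OC)c1 | intermediate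
7 | methyl malonyl chloride (methyl 3-chloro-3-oxopropanoate) | COC(=O)CC(=O)Cl | starting material
8 | methyl (R)-1-[3-methoxy-4-(3-methylbut-2-enyloxy)phenyl]prop-2-enyl propanedioate | COC(=O)CC(=O)O[C@H](C=C)c1ccc(OCC=C(C)C)c(OC)c1 | intermediate
9 | 4-acetamidobenzenesulfonyl azide | CC(=O)Nc1ccc(cc1)S(=O)(=O)N=[N+]=[N-] | starting material
10 | methyl (R)-1-[3-methoxy-4-(3-methylbut-2-enyloxy)phenyl]prop-2-enyl 2-diazopropanedioate | COC(=O)C(=[N+]=[N-])C(=O)O[C@H](C=C)c1ccc(OCC=C(C)C)c(OC)c1 | intermediate
11 | methyl (1S,4R,5R)-4-[3-methoxy-4-(3-methylbut-2-enyloxy)phenyl]-2-oxo-3-oxabicyclo[3.1.0]hexane-1-carboxylate (aryl anti to the cyclopropane) | C1[C@@H]2[C@@]1(C(=O)OC)C(=O)O[C@H]2c1ccc(OCC=C(C)C)c(OC)c1 | intermediate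
12 | 4-toluenesulfonyl chloride | Cc1ccc(cc1)S(=O)(=O)Cl | starting material
13 | 4-formyl-2-methoxyphenyl 4-methylbenzenesulfonate (O-tosylvanillin) | COc1cc(C=O)ccc1OS(=O)(=O)c1ccc(C)cc1 | intermediate
14 | iodomagnesium enolate of methyl (4R,5R)-4-(iodomethyl)-5-[3-methoxy-4-(3-methylbut-2-enyloxy)phenyl]-2-oxooxolane-3-carboxylate | IC[C@@H]1C(C(=O)OC)=C(O[Mg]I)O[C@H]1c1ccc(OCC=C(C)C)c(OC)c1 | intermediate
15 | iodomagnesium alkoxide of the aldol adduct of 14 at C3 with 13 (new C–C bond cis to CH2I) | IC[C@@H]1[C@@]([C@@H](O[Mg]I)c2ccc(OS(=O)(=O)c3ccc(C)cc3)c(OC)c2)(C(=O)OC)C(=O)O[C@H]1c1ccc(OCC=C(C)C)c(OC)c1 | intermediate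
16 | methyl (1R,2S,5S,6R)-2-[3-methoxy-4-(tosyloxy)phenyl]-6-[3-methoxy-4-(3-methylbut-2-enyloxy)phenyl]-8-oxo-3,7-dioxabicyclo[3.3.0]octane-1-carboxylate (cis-fused, both aryl groups exo) | COc1cc([C@@H]2OC[C@@H]3[C@@]2(C(=O)OC)C(=O)O[C@H]3c2ccc(OCC=C(C)C)c(OC)c2)ccc1OS(=O)(=O)c1ccc(C)cc1 | intermediate
17 | lithium carboxylate of 16 (CO2Li in place of CO2Me) | COc1cc([C@@H]2OC[C@@H]3[C@@]2(C(=O)[O-])C(=O)O[C@H]3c2ccc(OCC=C(C)C)c(OC)c2)ccc1OS(=O)(=O)c1ccc(C)cc1.[Li+] | intermediate
18 | (1R,2R,5S,6R)-2-[3-methoxy-4-(tosyloxy)phenyl]-6-[3-methoxy-4-(3-methylbut-2-enyloxy)phenyl]-3,7-dioxabicyclo[3.3.0]octan-8-one | COc1cc([C@@H]2OC[C@@H]3[C@H]2C(=O)O[C@H]3c2ccc(OCC=C(C)C)c(OC)c2)ccc1OS(=O)(=O)c1ccc(C)cc1 | intermediate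
19 | 4-{(2R,3S,4S)-4-[(R)-hydroxy[3-methoxy-4-(3-methylbut-2-enyloxy)phenyl]methyl]-3-(hydroxymethyl)oxolan-2-yl}-2-methoxyphenyl 4-methylbenzenesulfonate | COc1cc([C@@H]2OC[C@@H]([C@@H](O)c3ccc(OCC=C(C)C)c(OC)c3)[C@H]2CO)ccc1OS(=O)(=O)c1ccc(C)cc1 | intermediate
20 | primary methanesulfonate of 19 (CH2OMs on C3 of the oxolane) | COc1cc([C@@H]2OC[C@@H]([C@@H](O)c3ccc(OCC=C(C)C)c(OC)c3)[C@H]2COS(C)(=O)=O)ccc1OS(=O)(=O)c1ccc(C)cc1 | intermediate
21 | 4-{(1S,2R,5S,6R)-6-[3-methoxy-4-(3-methylbut-2-enyloxy)phenyl]-3,7-dioxabicyclo[3.3.0]octan-2-yl}-2-methoxyphenyl 4-methylbenzenesulfonate | COc1cc([C@@H]2OC[C@@H]3[C@H]2CO[C@H]3c2ccc(OCC=C(C)C)c(OC)c2)ccc1OS(=O)(=O)c1ccc(C)cc1 | intermediate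
22 | 4-{(1S,2R,5S,6R)-6-[3-methoxy-4-(3-methylbut-2-enyloxy)phenyl]-3,7-dioxabicyclo[3.3.0]octan-2-yl}-2-methoxyphenol | COc1cc([C@@H]2OC[C@@H]3[C@H]2CO[C@H]3c2ccc(OCC=C(C)C)c(OC)c2)ccc1O | target

**Summary**

Total step count: 12
Longest linear sequence: 11 steps (steps 1–6 and 8–12; step 7 is a one-step side branch)

**Steps most likely to fail**

1. Step 8 (proposed new method). The magnesium enolate may re-close to the cyclopropane or undergo retro-aldol faster than the aldolate is trapped; iodide may ionise the benzylic lactone C–O bond; or ring closure may occur with the aryl group endo. The fallback uses known chemistry with a pre-formed, singly activated γ-chloro lactone enolate in place of the Lewis acid/iodide relay. It sets out from 11 and 13 and comes back to the route at 18, so step 9 is skipped. Homoconjugate addition of HCl to 11 (Et3N·HCl, DMF, 90 °C) should give methyl (4R,5R)-4-(chloromethyl)-5-[3-methoxy-4-(3-methylbut-2-enyloxy)phenyl]-2-oxooxolane-3-carboxylate F1. Krapcho dealkoxycarbonylation (LiCl, wet DMSO, 130 °C) should then give (4R,5R)-4-(chloromethyl)-5-[3-methoxy-4-(3-methylbut-2-enyloxy)phenyl]oxolan-2-one F2. LiN(iPr)2 is added to a mixture of F2 and 13 in THF at −78 °C and the mixture is warmed to 25 °C. Aldol addition of the lithium enolate and closure of the cis aldolate onto the primary chloride (the known annulation of γ-halocarbanions with aldehydes to tetrahydrofurans) should give 18; having the aldehyde present from the start is meant to outrun the competing closure to a cyclopropane.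

2. Step 6. The carbenoid may divert into insertion into the activated allylic/benzylic C–H bond (β-lactone) or into addition to the electron-rich arene, and facial control by the carbinol centre may be poor (aryl syn to the cyclopropane). The fallback replaces carbenoid chemistry by a known oxidative radical cyclisation of allylic malonates. It sets out from 8 (step 5 is skipped) and comes back at 11. Mn(OAc)3·2H2O (2 equiv) and Cu(OAc)2·H2O in ethanol at 60 °C should generate the malonyl radical. Its 5-exo cyclisation places the aryl group trans to the new CH2 radical (chair-like transition state, aryl pseudo-equatorial), and oxidation of that radical by divalent copper lets the malonate carbon close the three-membered ring. No new compound arises on this way (entry F0).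

3. Step 9. At 130 °C the lactone enolate formed after loss of CO2 may expel the β-alkoxide (opening of ring A), the aryl prenyl ether may begin to rearrange by a [3,3] shift, or chloride may attack the sulfonate. The fallback replaces dealkylation at high temperature by acyl-oxygen hydrolysis and a neutral thermal decarboxylation. It sets out from 16 and comes back at 18. Me3SnOH in 1,2-dichloroethane at 80 °C should cleave the methyl ester to (1R,2S,5S,6R)-2-[3-methoxy-4-(tosyloxy)phenyl]-6-[3-methoxy-4-(3-methylbut-2-enyloxy)phenyl]-8-oxo-3,7-dioxabicyclo[3.3.0]octane-1-carboxylic acid F3. This α-carboxy lactone should lose CO2 in toluene at 90 °C through the usual six-membered transition state.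

**Further compounds**

F1 | step 8 | methyl (4R,5R)-4-(chloromethyl)-5-[3-methoxy-4-(3-methylbut-2-enyloxy)phenyl]-2-oxooxolane-3-carboxylate (both C3 epimers) | ClC[C@@H]1C(C(=O)OC)C(=O)O[C@H]1c1ccc(OCC=C(C)C)c(OC)c1
F2 | step 8 | (4R,5R)-4-(chloromethyl)-5-[3-methoxy-4-(3-methylbut-2-enyloxy)phenyl]oxolan-2-one | ClC[C@@H]1CC(=O)O[C@H]1c1ccc(OCC=C(C)C)c(OC)c1
F0 | step 6 | none | none
F3 | step 9 | (1R,2S,5S,6R)-2-[3-methoxy-4-(tosyloxy)phenyl]-6-[3-methoxy-4-(3-methylbut-2-enyloxy)phenyl]-8-oxo-3,7-dioxabicyclo[3.3.0]octane-1-carboxylic acid | COc1cc([C@@H]2OC[C@@H]3[C@@]2(C(=O)O)C(=O)O[C@H]3c2ccc(OCC=C(C)C)c(OC)c2)ccc1OS(=O)(=O)c1ccc(C)cc1
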